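A ratio is what two of us dispute in Tuesday's flask.

all flasks: L 0.44 M; G 1.4 mM

| flask | temperature | remark | time |
|---|---|---|---|
| Tuesday's | 35 °C | the very flask that is asked about, followed so far |  |
| Friday's | 41 °C | run made earlier |  |
| flask | 35 °C |  | 40 min |

| run | time / min | Z / % | L / % |
|---|---|---|---|
| Tuesday's | 3.00 | 45 | 42 |
| Tuesday's | 8.00 | 49 | 6 |
| Tuesday's | 15.0 | 33 | 0 |
| Tuesday's | 25.0 | 22 | 0 |
| Friday's | 3.00 | 49 | 17 |
| Friday's | 8.00 | 37 | 0 |
| Friday's | 15.0 | 31 | 0 |
| Friday's | 25.0 | 29 | 2 |

(standard deviation of a reading: 2 percentage points)

- elm: change nothing and wait 12 min more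
- alder: at 40 min add L, 50.0% of the amount charged, then wait 12 min
- oak: at 40 min add G, 100% of the amount charged, then wait 12 min
- larch: at 40 min raise the temperature by 20 K, then wait 12 min

* Z, in percent of the L first charged, at 40 min
* what to do for the largest gain in Z; "none" if nothing gains more than 2 percentage points (elm / alder / oak / larch / none)
* Z present, in percent of the L first charged, after oak
* Z present, in percent of the L first charged, after larch

- additions leave the volume as it is
- a reading or a percentage of Z counts all its forms, free or not

I call it the dark ratio: the part of the charge that reads neither as L nor as Z, over the part that reads as Z, (charge − [L] − [Z])/[Z], which is 3.55 at Tuesday's last reading. At Friday's last reading it is 2.38, lower in the warmer run.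

My view is that Z exchanges reversibly with a form that gives no reading, so the ratio tends to a value belonging to the temperature: thermodynamic control. The excess of Z over its last reading halves in about 5.40 min on Tuesday's readings and 3.50 min on Friday's. So the 2.78 half-lives after Tuesday's last reading put the flask near its plateau, and I say 22.0%.

Oak shifts no ratio, so it gains nothing. Alder, on my ratio, reaches 33.0%. Larch is 3.33 times the gap between the runs, which carries the ratio to 0.938 and Z to 51.6%, and the wait is 3.43 half-lives at Friday's pace. I back larch.

The forecast's maker reads the same fall as a first-order loss slowing from 0.07 to 0.04 per min, and holds that “G drives both steps and dies, with a strongly temperature-dependent decay”. The forecast says 17% now, alder as the best move, 6% after oak and 16.5% after larch.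

Tuesday's flask gives 24.4%, the best move is larch, and it reaches 49.1%, while oak leaves 24.4%.

    J ⇌ Z, rate k1*(cs1 - [Z]) while solid is left; crystals form when [Z] > cs1 (solubility = 0.380 M, k = 0.880 s⁻¹)
    L + G → D (k = 7.20 M⁻¹ s⁻¹, Ea = 55.0 kJ mol⁻¹)
    Z ⇌ E (K = 3.10, k = 0.00280 s⁻¹, Ea = 94.0 kJ mol⁻¹, ΔH = −46.0 kJ mol⁻¹)
    D → G + Z (k = 2.10 s⁻¹, Ea = 70.0 kJ mol⁻¹)
    (constants at 35 °C)

In Tuesday's flask G stands at 100% of its charge at 40.0 min. A falling Z, the forecast's picture, holds for the earlier stretch of that flask: read at 15 min it gives 30.4%, against 24.4% at 40 min and 24.4% at 400 min. In Tuesday's flask the dark part is E, and the ratio goes from 3.10 to 1.04 under larch. My two readings put the plateau of the flask run at 10 °C at a ratio of 18.7, yet at 40.0 min that flask stands at 0.154, with 20% of its L still free.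

(Readings and results are calculated on assumed constants; noise was put on by code.)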